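**Retrosynthetic overview**

- The target is (3R)-β-cryptoxanthin oleate. The acyl C–O bond is cut last (oleoyl chloride plus the carotenol), and C7=C8 is cut by a Julia–Kocienski union of a C10 ring A sulfone with the C30 β-apo-8'-carotenal, which carries ring B and the whole polyene.
- The feature the plan rests on: in ring A (C1–C6) the only stereocentre, the ester-bearing C3, is homoallylic to C5=C6. C3 and C4 therefore map onto the distal cis C3=C4 alkene of the achiral 3,4-didehydro ring of safranal.
- The C3 carbinol comes from a cis-3,4-oxirane on the safranate ring by palladium/formate cleavage of the allylic C4–O bond. The oxirane comes from enantioselective manganese-salen oxygen transfer to ethyl safranate.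
- Ring order: both carbocycles are bought (safranal, C30 aldehyde). The only ring formed is the temporary oxirane, closed in step 3 and opened in step 4.

Key step: step 3

**Assumptions (remarks on the chemistry)**

- The sense of induction is taken from the established behaviour of this manganese salen chloride with cis-alkenes conjugated on one side (indene, 1,2-dihydronaphthalene, 2,2-dimethylchromene): the (R,R) complex makes the oxirane carbon next to the conjugating group R. On that basis the (R,R) complex is specified. If this substrate showed the opposite sense, the (S,S) complex would be used with nothing else changed.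
- The C3 descriptor is S in the oxirane and R in the carbinol for the same spatial arrangement, because C4 loses its oxygen and falls below C2 in CIP rank.
- All polyene operations (steps 9–11) are run under argon in subdued light.

**Route**

Step 1
Reactants: 1 safranal (2,6,6-trimethylcyclohexa-1,3-diene-1-carbaldehyde)
Product: 2 safranic acid (2,6,6-trimethylcyclohexa-1,3-diene-1-carboxylic acid)
Conditions: NaClO2, NaH2PO4, 2-methyl-2-butene, t-BuOH/H2O, 0 °C to rt
Reagents that add atoms: sodium chlorite, [Na+].[O-]Cl=O
Why: Pinnick oxidation: chlorous acid adds to the hindered aldehyde and fragments to the acid, while 2-methyl-2-butene traps the HOCl formed so that the ring diene is not chlorinated.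

Step 2
Reactants: 2 safranic acid
Product: 3 ethyl safranate (ethyl 2,6,6-trimethylcyclohexa-1,3-diene-1-carboxylate)
Conditions: EtI, K2CO3, DMF, rt
Reagents that add atoms: iodoethane, CCI
Why: Carboxylate O-alkylation (SN2 on iodoethane) takes place away from the crowded carbonyl carbon, so it is not slowed by the two flanking substituents as a Fischer esterification would be.

Step 3
Reactants: 3 ethyl safranate
Product: 4 ethyl (1R,6S)-2,4,4-trimethyl-7-oxabicyclo[4.1.0]hept-2-ene-3-carboxylate (ethyl cis-3,4-epoxysafranate; carotenoid numbering 3S,4R)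
Conditions: (R,R)-chloro[N,N'-bis(3,5-di-tert-butylsalicylidene)-1,2-cyclohexanediaminato]manganese (trivalent manganese, 5 mol%), 4-phenylpyridine N-oxide (20 mol%), aq. NaOCl (pH 11.3, Na2HPO4 buffer), CH2Cl2, 0 °C; isolation on Et3N-deactivated silica
Reagents that add atoms: sodium hypochlorite, [Na+].[O-]Cl
Why: NaOCl oxidises the trivalent manganese salen chloride to an oxo-manganese species (pentavalent manganese) that meets the cis-disubstituted C3=C4 bond side-on; the C3–O bond forms first and leaves a C4 radical stabilised by C5=C6 and the ester, which collapses on the same oxygen to form C4–O. The closest known reaction type is the Jacobsen epoxidation of cis-disubstituted alkenes conjugated to an aryl, alkenyl or alkynyl group, cyclic 1,3-dienes and dienoates included. The oxirane (O, C3, C4) is closed by this stepwise two-bond oxygen-atom transfer, a formal [2+1] addition ending in a 3-exo radical recombination at C4, and the six-membered ring allows only the cis fusion, so no trans isomer can leak out through the radical. C3 and C4 are both set by the enantioface chosen by the (R,R) ligand (C3 S and C4 R in the oxirane, which is the C3–O configuration of the target), and their cis relation is fixed by the ring. The step needs enantiofacial selectivity, supplied by the ligand and helped by the contrast between the flat conjugated C4 side and the CH2–CMe2 side, and site selectivity, secured because C5=C6 is tetrasubstituted, shielded by the gem-dimethyl group and electron-poor through the ester.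

Step 4
Reactants: 4 ethyl cis-3,4-epoxysafranate
Product: 5 ethyl (4R)-4-hydroxy-2,6,6-trimethylcyclohex-1-ene-1-carboxylate (ethyl (3R)-3-hydroxy-β-cyclogeranate)
Conditions: Pd2(dba)3·CHCl3 (2.5 mol%), PBu3 (5 mol%), HCO2H (5 equiv), Et3N (2 equiv), 1,4-dioxane, rt
Reagents that add atoms: none
Why: Tsuji-type palladium-catalysed formate hydrogenolysis of an alkenyl oxirane: zerovalent palladium ionises the allylic C4–O bond to a π-allyl complex over C4–C6, the formate ligand loses CO2, and the hydride goes to C4 (the terminus remote from the ester, as with γ,δ-epoxy-α,β-enoates), which leaves C5=C6 conjugated and the C3 stereocentre untouched.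

Step 5
Reactants: 5 ethyl (3R)-3-hydroxy-β-cyclogeranate
Product: 6 ethyl (4R)-4-[(tert-butyldimethylsilyl)oxy]-2,6,6-trimethylcyclohex-1-ene-1-carboxylate
Conditions: TBSCl, imidazole, DMF, rt
Reagents that add atoms: tert-butyldimethylsilyl chloride, CC(C)(C)[Si](C)(C)Cl
Why: Imidazole-promoted O-silylation of an unhindered secondary alcohol masks the carbinol for the hydride, Mitsunobu and carbanion steps; the stereocentre is not involved.

Step 6
Reactants: 6 silyl ether ester
Product: 7 {(4R)-4-[(tert-butyldimethylsilyl)oxy]-2,6,6-trimethylcyclohex-1-en-1-yl}methanol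
Conditions: i-Bu2AlH (2.5 equiv), CH2Cl2, −78 to 0 °C; aq. potassium sodium tartrate
Reagents that add atoms: none
Why: i-Bu2AlH reduction of the ester gives the primary allylic alcohol (1,2-reduction only, as the tetrasubstituted alkene is inert) and the silyl ether is stable to the hydride.

Step 7
Reactants: 7 allylic alcohol
Product: 8 5-[({(4R)-4-[(tert-butyldimethylsilyl)oxy]-2,6,6-trimethylcyclohex-1-en-1-yl}methyl)sulfanyl]-1-phenyl-1H-tetrazole
Conditions: 1-phenyl-1H-tetrazole-5-thiol, PPh3, DIAD, THF, 0 °C to rt
Reagents that add atoms: 1-phenyl-1H-tetrazole-5-thiol, Sc1nnnn1-c1ccccc1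
Why: Mitsunobu thioetherification: the primary allylic oxyphosphonium is displaced at C7 by the acidic thiol in an SN2 reaction, and SN2' attack on the tetrasubstituted C5 is sterically excluded.

Step 8
Reactants: 8 tetrazolyl sulfide
Product: 9 5-[({(4R)-4-[(tert-butyldimethylsilyl)oxy]-2,6,6-trimethylcyclohex-1-en-1-yl}methyl)sulfonyl]-1-phenyl-1H-tetrazole
Conditions: (NH4)6Mo7O24·4H2O (10 mol%), 30% aq. H2O2, EtOH, 0 °C to rt
Reagents that add atoms: hydrogen peroxide, OO
Why: Molybdate-catalysed peroxide oxidation of sulfide to sulfone: the peroxomolybdate oxidises sulfur far faster than the hindered tetrasubstituted alkene, which a peracid would attack, and the silyl ether tolerates the mild medium.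

Step 9
Reactants: 9 tetrazolyl sulfone; 10 β-apo-8'-carotenal (all-E C30 aldehyde)
Product: 12 (3R)-β-cryptoxanthin tert-butyldimethylsilyl ether (all-E), via potassium sulfonyl carbanion 11 (not isolated)
Conditions: KN(SiMe3)2, THF, −78 °C; then 10 in THF, −78 °C to rt
Reagents that add atoms: none
Why: Julia–Kocienski olefination: the premetalated sulfone adds to the non-enolisable polyenal, Smiles transfer of the tetrazole and loss of SO2 form C7=C8, and E geometry should be favoured because a 7Z alkene would clash with the C1 and C5 ring methyls (any Z component is isomerised thermally at the next stage).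

Step 10
Reactants: 12 silyl ether of β-cryptoxanthin
Product: 13 (3R)-β-cryptoxanthin ((3R,all-E)-β,β-caroten-3-ol)
Conditions: Bu4NF, THF, rt; then brief reflux in heptane/EtOH and crystallisation
Reagents that add atoms: none
Why: Fluoride desilylation is driven by the Si–F bond and leaves the polyene alone; heating and crystallisation is the usual carotenoid Z-to-E equilibration that collects the all-E isomer.

Step 11
Reactants: 13 (3R)-β-cryptoxanthin; 14 oleoyl chloride
Product: 15 (3R)-β-cryptoxanthin oleate ((3R)-β,β-caroten-3-yl (9Z)-octadec-9-enoate), the target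
Conditions: pyridine, DMAP (cat.), CH2Cl2, 0 °C to rt
Reagents that add atoms: none
Why: DMAP-catalysed acylation of the secondary carbinol by the acyl chloride forms the ester with retention at C3 (the C–O bond is not broken) and without touching the 9Z alkene or the polyene.

**Compound list**

1 | safranal | CC1=C(C=O)C(C)(C)CC=C1 | starting material
2 | safranic acid | CC1=C(C(=O)O)C(C)(C)CC=C1 | intermediate
3 | ethyl safranate | CCOC(=O)C1=C(C)C=CCC1(C)C | intermediate
4 | ethyl (1R,6S)-2,4,4-trimethyl-7-oxabicyclo[4.1.0]hept-2-ene-3-carboxylate (ethyl cis-3,4-epoxysafranate) | CCOC(=O)C1=C(C)[C@H]2O[C@H]2CC1(C)C | intermediate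
5 | ethyl (4R)-4-hydroxy-2,6,6-trimethylcyclohex-1-ene-1-carboxylate | CCOC(=O)C1=C(C)C[C@@H](O)CC1(C)C | intermediate
6 | ethyl (4R)-4-[(tert-butyldimethylsilyl)oxy]-2,6,6-trimethylcyclohex-1-ene-1-carboxylate | CCOC(=O)C1=C(C)C[C@@H](O[Si](C)(C)C(C)(C)C)CC1(C)C | intermediate
7 | {(4R)-4-[(tert-butyldimethylsilyl)oxy]-2,6,6-trimethylcyclohex-1-en-1-yl}methanol | OCC1=C(C)C[C@@H](O[Si](C)(C)C(C)(C)C)CC1(C)C | intermediate
8 | 5-[({(4R)-4-[(tert-butyldimethylsilyl)oxy]-2,6,6-trimethylcyclohex-1-en-1-yl}methyl)sulfanyl]-1-phenyl-1H-tetrazole | S(CC1=C(C)C[C@@H](O[Si](C)(C)C(C)(C)C)CC1(C)C)c2nnnn2-c3ccccc3 | intermediate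
9 | 5-[({(4R)-4-[(tert-butyldimethylsilyl)oxy]-2,6,6-trimethylcyclohex-1-en-1-yl}methyl)sulfonyl]-1-phenyl-1H-tetrazole | O=S(=O)(CC1=C(C)C[C@@H](O[Si](C)(C)C(C)(C)C)CC1(C)C)c2nnnn2-c3ccccc3 | intermediate
10 | β-apo-8'-carotenal (all-E) | O=C/C(C)=C/C=C/C(C)=C/C=C/C=C(C)/C=C/C=C(C)/C=C/C1=C(C)CCCC1(C)C | starting material
11 | potassium salt of the C7 carbanion of sulfone 9 | [K+].[CH-](C1=C(C)C[C@@H](O[Si](C)(C)C(C)(C)C)CC1(C)C)S(=O)(=O)c2nnnn2-c3ccccc3 | intermediate (not isolated)
12 | (3R)-β-cryptoxanthin tert-butyldimethylsilyl ether | CC(C)(C)[Si](C)(C)O[C@@H]1CC(C)=C(/C=C/C(C)=C/C=C/C(C)=C/C=C/C=C(C)/C=C/C=C(C)/C=C/C2=C(C)CCCC2(C)C)C(C)(C)C1 | intermediate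
13 | (3R)-β-cryptoxanthin | O[C@@H]1CC(C)=C(/C=C/C(C)=C/C=C/C(C)=C/C=C/C=C(C)/C=C/C=C(C)/C=C/C2=C(C)CCCC2(C)C)C(C)(C)C1 | intermediate
14 | oleoyl chloride | CCCCCCCC/C=C\CCCCCCCC(=O)Cl | starting material
15 | (3R)-β-cryptoxanthin oleate | CCCCCCCC/C=C\CCCCCCCC(=O)O[C@@H]1CC(C)=C(/C=C/C(C)=C/C=C/C(C)=C/C=C/C=C(C)/C=C/C=C(C)/C=C/C2=C(C)CCCC2(C)C)C(C)(C)C1 | target

**Step count**

Total: 11 steps. Longest linear sequence: 11 steps (1 to 15). Compounds 10 and 14 are bought and enter in steps 9 and 11.

**Steps most likely to fail, with fallbacks**

Step 3. The risk is insufficient enantiofacial discrimination on this unreported dienoate, or loss of the acid-labile alkenyl oxirane during reaction and isolation. The fallback sets out from 3 and replaces asymmetric catalysis by resolution. Peracid epoxidation (mCPBA, NaHCO3, CH2Cl2, 0 °C) attacks the γ,δ-alkene C3=C4 of the dienoate and should give the racemic cis-oxirane F1. The conditions of step 4 would convert it to the racemic hydroxy ester F2. Lipase-catalysed transesterification (Burkholderia cepacia lipase, vinyl acetate, t-BuOMe, 30 °C) is expected by the Kazlauskas rule to acylate the (R)-alcohol, whose larger flank is the C2/CMe2 side. This would give the (R)-acetate F3 and leave the (S)-alcohol F4, the two being separated by chromatography. Ethanolysis of F3 (K2CO3, EtOH, rt) returns to the route at 5. If the enzyme preferred the other enantiomer, the unreacted alcohol would be the (R) series and would be taken on directly as 5.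

Step 4. The risk is hydride delivery to the wrong allyl terminus (C6, giving the deconjugated ring), or slow ionisation at the hindered tetrasubstituted alkene with competing isomerisation of the oxirane to a ketone. The fallback sets out from 4 and uses a nucleophile and radical sequence with no π-allyl intermediate. Sodium phenylselenolate (PhSeSePh, NaBH4, EtOH, 0 °C) opens the oxirane at the allylic C4 with inversion to the trans-hydroxy selenide F5. Bu3SnH with AIBN (toluene, 80 °C) then cleaves the C–Se bond, and the allyl radical should take hydrogen at the less hindered C4 to give the conjugated ester. This returns to the route at 5.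

Step 9. The risk is slow addition of the hindered C7 carbanion to the polyenal, decomposition of the metalated allylic sulfone before it adds, or poor E/Z control at C7=C8. The fallback sets out from 7 and replaces the sulfone by a Wittig reagent. Ph3P·HBr in MeOH at rt converts the allylic alcohol into the phosphonium salt and removes the silyl group in the same operation, giving the hydroxy phosphonium bromide F6. Wittig reaction of F6 with 10 (NaOMe, MeOH/CH2Cl2, rt) followed by thermal Z-to-E isomerisation in refluxing heptane/EtOH and crystallisation returns to the route at 13; steps 7 to 10 are then not needed.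

**Further compounds**

F1 | step 3 | racemic ethyl cis-3,4-epoxysafranate (ethyl 2,4,4-trimethyl-7-oxabicyclo[4.1.0]hept-2-ene-3-carboxylate) | CCOC(=O)C1=C(C)C2OC2CC1(C)C
F2 | step 3 | racemic ethyl 4-hydroxy-2,6,6-trimethylcyclohex-1-ene-1-carboxylate | CCOC(=O)C1=C(C)CC(O)CC1(C)C
F3 | step 3 | ethyl (4R)-4-acetoxy-2,6,6-trimethylcyclohex-1-ene-1-carboxylate | CCOC(=O)C1=C(C)C[C@@H](OC(C)=O)CC1(C)C
F4 | step 3 | ethyl (4S)-4-hydroxy-2,6,6-trimethylcyclohex-1-ene-1-carboxylate (unreacted enantiomer) | CCOC(=O)C1=C(C)C[C@H](O)CC1(C)C
F5 | step 4 | ethyl (3S,4S)-4-hydroxy-2,6,6-trimethyl-3-(phenylselanyl)cyclohex-1-ene-1-carboxylate | CCOC(=O)C1=C(C)[C@H]([Se]c2ccccc2)[C@@H](O)CC1(C)C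
F6 | step 9 | {[(4R)-4-hydroxy-2,6,6-trimethylcyclohex-1-en-1-yl]methyl}triphenylphosphonium bromide | O[C@@H]1CC(C)=C(C[P+](c2ccccc2)(c3ccccc3)c4ccccc4)C(C)(C)C1.[Br-]
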